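**Retrosynthetic overview**

1. The bromohydrin is made last: a catalyst-controlled bromohydroxylation of the terminal C=C of a (Z)-1,3-diene forms the carbinol C–O bond together with the primary C–Br bond and sets the carbinol centre.
2. The (Z)-diene comes from a (Z)-alkenyl iodide (Stille vinylation), itself made from an aldehyde by an α-iodo-ylide Wittig reaction.
3. The only carbocycle (the cyclohexane) is closed by an enantiospecific bromonium/allylsilane cyclisation of an acyclic β-bromo ester; this sets both ring stereocentres and the exocyclic methylene.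
4. The β-bromo ester comes from an (R)-epoxide (Shi epoxidation) opened by bromide with inversion; the (Z)-allylsilane comes from nickel-catalysed ring-opening of a 5-alkyl-2,3-dihydrofuran.
5. Starting materials are 5-bromo-2-methylpent-2-ene and 2,3-dihydrofuran; ring order: oxirane (temporary), then cyclohexane.

Assumption: step 1 gives about 93 % ee (typical for 2-methylalk-2-enes), and the minor ring enantiomer, which ends as a diastereomer of the final product, is removed there by chromatography.

**Step 1**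
Reactants: 1 5-bromo-2-methylpent-2-ene
Product: 2 (R)-3-(2-bromoethyl)-2,2-dimethyloxirane
Conditions: D-fructose-derived Shi ketone (30 mol %), KHSO5 (as Oxone), K2CO3, Bu4NHSO4, MeCN/dimethoxymethane–aq. Na2B4O7 buffer (pH 10.5), 0 °C
Reagents that add atoms: potassium peroxymonosulfate, [K+].[O-]S(=O)(=O)OO
Why: Shi asymmetric epoxidation of the only (trisubstituted) alkene through the spiro dioxirane transition state gives the (R)-epoxide, which fixes the absolute configuration of the future C–Br carbon.

**Step 2**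
Reactants: 3 2,3-dihydrofuran; 2 (R)-3-(2-bromoethyl)-2,2-dimethyloxirane
Product: 5 5-{2-[(2R)-3,3-dimethyloxiran-2-yl]ethyl}-2,3-dihydrofuran, via 5-lithio-2,3-dihydrofuran 4 (not isolated)
Conditions: 3 (1.6 equiv), t-BuLi, THF, −78 → 0 °C; then 2, DMPU, −30 °C → rt
Reagents that add atoms: none
Why: α-Lithiation of the cyclic enol ether and SN2 alkylation by the primary bromide; the hindered trisubstituted epoxide is inert to the alkenyllithium without a Lewis acid, so the stereocentre is untouched.

**Step 3**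
Reactants: 5 5-{2-[(2R)-3,3-dimethyloxiran-2-yl]ethyl}-2,3-dihydrofuran
Product: 6 (3Z)-6-[(2R)-3,3-dimethyloxiran-2-yl]-4-[(trimethylsilyl)methyl]hex-3-en-1-ol
Conditions: Ni(cod)2 (5 mol %), LiCH2SiMe3 (1.5 equiv), toluene, rt, 2 h; then H2O
Reagents that add atoms: (trimethylsilyl)methyllithium, [Li]C[Si](C)(C)C
Why: Nickel-catalysed C(sp2)–O activation with ring-opening cross-coupling of a cyclic enol ether (Wenkert–Kocienski type) replaces oxygen by CH2SiMe3 with retention, so the silylmethyl group is cis to the hydroxyethyl chain (Z-allylsilane); the short reaction at room temperature is expected to spare the epoxide.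

**Step 4**
Reactants: 6 (3Z)-6-[(2R)-3,3-dimethyloxiran-2-yl]-4-[(trimethylsilyl)methyl]hex-3-en-1-ol
Product: 7 (3Z)-6-[(2R)-3,3-dimethyloxiran-2-yl]-4-[(trimethylsilyl)methyl]hex-3-enal
Conditions: Dess–Martin periodinane, pyridine, CH2Cl2, 0 °C; used crude
Reagents that add atoms: none
Why: Buffered Dess–Martin oxidation gives the β,γ-unsaturated aldehyde without touching epoxide or allylsilane, and immediate use avoids conjugation.

**Step 5**
Reactants: 7 (3Z)-6-[(2R)-3,3-dimethyloxiran-2-yl]-4-[(trimethylsilyl)methyl]hex-3-enal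
Product: 8 (3R)-3-{(3Z,6Z)-7-iodo-3-[(trimethylsilyl)methyl]octa-3,6-dien-1-yl}-2,2-dimethyloxirane
Conditions: EtPPh3I, n-BuLi, THF, rt; I2, −78 °C; NaN(SiMe3)2, −20 °C; then 7, −78 °C
Reagents that add atoms: ethyltriphenylphosphonium iodide, CC[P+](c1ccccc1)(c1ccccc1)c1ccccc1.[I-]; iodine, [I][I]
Why: Stork–Zhao-type Wittig olefination with the α-iodo ylide Ph3P=C(I)CH3 is kinetically cis-selective and puts iodine and the chain on the same side, giving the (Z)-2-iodoalk-2-ene (typically ≥ 10:1).

**Step 6**
Reactants: 8 (3R)-3-{(3Z,6Z)-7-iodo-3-[(trimethylsilyl)methyl]octa-3,6-dien-1-yl}-2,2-dimethyloxirane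
Product: 10 (3S,6Z,9Z)-3-bromo-10-iodo-2-methyl-6-[(trimethylsilyl)methyl]undeca-6,9-dien-2-yl 2,3,5,6-tetrafluorobenzoate, via lithium bromo-alkoxide 9 (not isolated)
Conditions: Li2NiBr4 (1.2 equiv), THF, 0 °C → rt; then 2,3,5,6-tetrafluorobenzoyl chloride, DMAP (cat.), 0 °C
Reagents that add atoms: Li2NiBr4, [Li+].[Li+].Br[Ni-2](Br)(Br)Br; 2,3,5,6-tetrafluorobenzoyl chloride, O=C(Cl)c1c(F)c(F)cc(F)c1F
Why: SN2 epoxide opening by the soft bromide of Li2NiBr4 at the less substituted carbon inverts it ((R)-C–O becomes (S)-C–Br, the ring C–Br centre of the target), and acylating the tertiary alkoxide in the same flask prevents re-closure and installs the leaving group.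

**Step 7**
Reactants: 10 (3S,6Z,9Z)-3-bromo-10-iodo-2-methyl-6-[(trimethylsilyl)methyl]undeca-6,9-dien-2-yl 2,3,5,6-tetrafluorobenzoate
Product: 11 (1S,3R)-1-bromo-3-[(2Z)-3-iodobut-2-en-1-yl]-2,2-dimethyl-4-methylidenecyclohexane
Conditions: TMSOTf (10 mol %), 2,6-di-tert-butylpyridine (20 mol %), CH2Cl2 (0.005 M), −78 → −40 °C
Reagents that add atoms: none
Why: Ionisation of the tertiary ester with anchimeric assistance by the neighbouring bromine gives a configurationally defined bromonium ion that the allylsilane captures anti to Br through a chair transition state (enantiospecific bromonium-initiated cation–olefin cyclisation with Sakurai-type termination); Br and side chain both end equatorial (cis, ring CH = R), and loss of silicon gives only the exocyclic methylene and regenerates TMSOTf.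

**Step 8**
Reactants: 11 (1S,3R)-1-bromo-3-[(2Z)-3-iodobut-2-en-1-yl]-2,2-dimethyl-4-methylidenecyclohexane
Product: 12 (1S,3R)-1-bromo-2,2-dimethyl-4-methylidene-3-[(2Z)-3-methylpenta-2,4-dien-1-yl]cyclohexane
Conditions: Bu3SnCH=CH2, Pd(PPh3)4 (5 mol %), CuI (10 mol %), DMF, 40 °C
Reagents that add atoms: tributyl(vinyl)stannane, C=C[Sn](CCCC)(CCCC)CCCC
Why: Stille coupling at the alkenyl iodide retains the Z geometry, and the hindered secondary alkyl bromide does not undergo oxidative addition under these conditions.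

**Step 9**
Reactants: 12 (1S,3R)-1-bromo-2,2-dimethyl-4-methylidene-3-[(2Z)-3-methylpenta-2,4-dien-1-yl]cyclohexane
Product: 13 (2S,3Z)-1-bromo-5-[(1R,3S)-3-bromo-2,2-dimethyl-6-methylidenecyclohexyl]-3-methylpent-3-en-2-ol
Conditions: (DHQD)2PHAL (10 mol %), N-bromobenzamide (1.1 equiv), H2O (20 equiv), (+)-camphorsulfonic acid (10 mol %), MeCN, −40 °C
Reagents that add atoms: N-bromobenzamide, O=C(NBr)c1ccccc1; water, O
Why: Proposed new method: site- and enantioselective bromohydroxylation of the terminal C=C of an unfunctionalised cis-1,3-diene, in which the protonated cinchona dimer binds the N-bromoamide and transfers Br+ to the unhindered, conjugation-activated terminal carbon while water held in the phthalazine pocket attacks the allyl-stabilised neighbouring carbon anti to bromine in a concerted, nucleophile-assisted addition, so that the more hindered exocyclic and trisubstituted alkenes should not compete, no free bromonium ion is released (no racemisation by olefin-to-olefin Br+ transfer, no 1,4-capture), the 3Z alkene is untouched and the catalyst pocket selects the alkene face that gives the (S)-carbinol; the closest known reaction type is the (DHQD)2PHAL-catalysed asymmetric bromohydroxylation of cinnamyl alcohols (and related cinchona-catalysed halofunctionalisations), not yet shown for dienes lacking a hydrogen-bonding handle.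

**Compound list**

1 | 5-bromo-2-methylpent-2-ene | CC(C)=CCCBr | starting material
2 | (R)-3-(2-bromoethyl)-2,2-dimethyloxirane | CC1(C)O[C@@H]1CCBr | intermediate
3 | 2,3-dihydrofuran | C1CC=CO1 | starting material
4 | 5-lithio-2,3-dihydrofuran | [Li]C1=CCCO1 | intermediate
5 | 5-{2-[(2R)-3,3-dimethyloxiran-2-yl]ethyl}-2,3-dihydrofuran | CC1(C)O[C@@H]1CCC1=CCCO1 | intermediate
6 | (3Z)-6-[(2R)-3,3-dimethyloxiran-2-yl]-4-[(trimethylsilyl)methyl]hex-3-en-1-ol | OCC/C=C(\C[Si](C)(C)C)CC[C@H]1OC1(C)C | intermediate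
7 | (3Z)-6-[(2R)-3,3-dimethyloxiran-2-yl]-4-[(trimethylsilyl)methyl]hex-3-enal | O=CC/C=C(\C[Si](C)(C)C)CC[C@H]1OC1(C)C | intermediate
8 | (3R)-3-{(3Z,6Z)-7-iodo-3-[(trimethylsilyl)methyl]octa-3,6-dien-1-yl}-2,2-dimethyloxirane | C/C(I)=C/C/C=C(\C[Si](C)(C)C)CC[C@H]1OC1(C)C | intermediate
9 | lithium (3S,6Z,9Z)-3-bromo-10-iodo-2-methyl-6-[(trimethylsilyl)methyl]undeca-6,9-dien-2-olate | C/C(I)=C/C/C=C(\C[Si](C)(C)C)CC[C@H](Br)C(C)(C)O[Li] | intermediate
10 | (3S,6Z,9Z)-3-bromo-10-iodo-2-methyl-6-[(trimethylsilyl)methyl]undeca-6,9-dien-2-yl 2,3,5,6-tetrafluorobenzoate | C/C(I)=C/C/C=C(\C[Si](C)(C)C)CC[C@H](Br)C(C)(C)OC(=O)c1c(F)c(F)cc(F)c1F | intermediate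
11 | (1S,3R)-1-bromo-3-[(2Z)-3-iodobut-2-en-1-yl]-2,2-dimethyl-4-methylidenecyclohexane | C=C1CC[C@H](Br)C(C)(C)[C@@H]1C/C=C(/C)I | intermediate
12 | (1S,3R)-1-bromo-2,2-dimethyl-4-methylidene-3-[(2Z)-3-methylpenta-2,4-dien-1-yl]cyclohexane | C=C1CC[C@H](Br)C(C)(C)[C@@H]1C/C=C(/C)C=C | intermediate
13 | (2S,3Z)-1-bromo-5-[(1R,3S)-3-bromo-2,2-dimethyl-6-methylidenecyclohexyl]-3-methylpent-3-en-2-ol | C=C1CC[C@H](Br)C(C)(C)[C@@H]1C/C=C(/C)[C@H](O)CBr | target

**Totals and risks**

Total step count: 9. Longest linear sequence: 9 (1 → 13; 3 enters at step 2).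

Steps most likely to fail:

**Step 9 (the new reaction).** Site selectivity among three alkenes, 1,2- versus 1,4-capture and the ee are all unproven, and the facial sense of the ligand is assigned only by analogy. If the (R)-carbinol forms, the pseudoenantiomer (DHQ)2PHAL is used instead. The fallback uses known chemistry, sets out from 12 and returns at 13. Pt(dba)3/TADDOL-derived phosphonite-catalysed enantioselective 1,2-diboration of the terminal alkene with B2pin2 (THF, 60 °C; ligand enantiomer chosen for the 2R product) gives the 1,2-bis(boronate) F1. A cis-diene cannot reach the s-cis form needed for 1,4-addition, and the 1,1-disubstituted exocyclic alkene is inert. NaOH/H2O2 oxidation with retention gives the (2S)-diol F2. Bu2SnO-catalysed monosulfonylation (TsCl, Et3N, CH2Cl2) gives the primary tosylate F3, and LiBr in acetone at 50 °C gives 13.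

**Step 7.** The electron-rich allylsilane may take up Br+ intermolecularly or be protodesilylated, and any olefin-to-olefin Br+ transfer erodes the ee. The fallback sets out from 5 and returns at 11; it uses the dihydrofuran itself as terminating nucleophile and makes the exocyclic methylene from a ketone. Compound 5 is opened and acylated exactly as in step 6, giving lithium alkoxide F4 and then tetrafluorobenzoate F5. TMSOTf (1.1 equiv) with 2,6-di-tert-butylpyridine in CH2Cl2 at −78 °C, followed by aqueous acid, lets the enol ether carbon close the six-membered ring on the bromonium ion. Hydrolysis of the oxocarbenium ion gives hydroxy ketone F6, whose side chain α to the carbonyl settles equatorial, cis to bromine. Takai–Lombardo methylenation (Zn, CH2Br2, TiCl4) gives methylidene alcohol F7, Dess–Martin oxidation gives aldehyde F8, and the α-iodo-ylide Wittig reaction of step 5 gives 11.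

**Step 6.** The regiochemistry of bromide attack on a trisubstituted epoxide and the one-flask acylation of a hindered tertiary alkoxide are both uncertain. The fallback sets out from 8 and returns at 11. The epoxide is opened deliberately at the tertiary carbon with MgBr2·OEt2 (Et2O, −20 °C) to give the regioisomeric bromohydrin F9, a secondary alcohol with its C–O configuration retained. The unhindered secondary hydroxyl is acylated (2,3,5,6-tetrafluorobenzoyl chloride, pyridine, DMAP) to give ester F10. Ionisation under the conditions of step 7 then lets the tertiary bromide displace the secondary ester from the rear; this gives the same bromonium ion as 10 does, and therefore 11.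

**Further compounds**

F1 | step 9 | 2,2'-{(2R,3Z)-5-[(1R,3S)-3-bromo-2,2-dimethyl-6-methylidenecyclohexyl]-3-methylpent-3-ene-1,2-diyl}bis(4,4,5,5-tetramethyl-1,3,2-dioxaborolane) | C=C1CC[C@H](Br)C(C)(C)[C@@H]1C/C=C(/C)[C@H](B1OC(C)(C)C(C)(C)O1)CB1OC(C)(C)C(C)(C)O1
F2 | step 9 | (2S,3Z)-5-[(1R,3S)-3-bromo-2,2-dimethyl-6-methylidenecyclohexyl]-3-methylpent-3-ene-1,2-diol | C=C1CC[C@H](Br)C(C)(C)[C@@H]1C/C=C(/C)[C@H](O)CO
F3 | step 9 | (2S,3Z)-5-[(1R,3S)-3-bromo-2,2-dimethyl-6-methylidenecyclohexyl]-2-hydroxy-3-methylpent-3-en-1-yl 4-methylbenzenesulfonate | C=C1CC[C@H](Br)C(C)(C)[C@@H]1C/C=C(/C)[C@H](O)COS(=O)(=O)c1ccc(C)cc1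
F4 | step 7 | lithium (3S)-3-bromo-5-(4,5-dihydrofuran-2-yl)-2-methylpentan-2-olate | [Li]OC(C)(C)[C@@H](Br)CCC1=CCCO1
F5 | step 7 | (3S)-3-bromo-5-(4,5-dihydrofuran-2-yl)-2-methylpentan-2-yl 2,3,5,6-tetrafluorobenzoate | CC(C)(OC(=O)c1c(F)c(F)cc(F)c1F)[C@@H](Br)CCC1=CCCO1
F6 | step 7 | (2S,4S)-4-bromo-2-(2-hydroxyethyl)-3,3-dimethylcyclohexan-1-one | O=C1CC[C@H](Br)C(C)(C)[C@@H]1CCO
F7 | step 7 | 2-[(1R,3S)-3-bromo-2,2-dimethyl-6-methylidenecyclohexyl]ethan-1-ol | C=C1CC[C@H](Br)C(C)(C)[C@@H]1CCO
F8 | step 7 | 2-[(1R,3S)-3-bromo-2,2-dimethyl-6-methylidenecyclohexyl]acetaldehyde | C=C1CC[C@H](Br)C(C)(C)[C@@H]1CC=O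
F9 | step 6 | (3R,6Z,9Z)-2-bromo-10-iodo-2-methyl-6-[(trimethylsilyl)methyl]undeca-6,9-dien-3-ol | C/C(I)=C/C/C=C(\C[Si](C)(C)C)CC[C@@H](O)C(C)(C)Br
F10 | step 6 | (3R,6Z,9Z)-2-bromo-10-iodo-2-methyl-6-[(trimethylsilyl)methyl]undeca-6,9-dien-3-yl 2,3,5,6-tetrafluorobenzoate | C/C(I)=C/C/C=C(\C[Si](C)(C)C)CC[C@@H](OC(=O)c1c(F)c(F)cc(F)c1F)C(C)(C)Br
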